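The constants used here are invented.

If the left-handed product is to stop following the catalyst loading, the balance of the reagent is the place to look.

    reagent + catalyst intermediate A → free catalyst + left-handed product (k1 = 874 M⁻¹ s⁻¹)
    free catalyst + left-handed substrate ⇌ catalyst intermediate A (K2 = 140 M⁻¹, k2 = 2.51 × 10⁵ M⁻¹ s⁻¹)
    precatalyst → free catalyst (k3 = 0.00760 s⁻¹)
    free catalyst + right-handed substrate ⇌ catalyst intermediate B (K4 = 520 M⁻¹, k4 = 11700 M⁻¹ s⁻¹)
    reagent + catalyst intermediate B → free catalyst + right-handed product (k5 = 168 M⁻¹ s⁻¹)

| setting | zeta | eta | epsilon | beta |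
|---|---|---|---|---|
| left-handed substrate | 0.0050 M | 0.0050 M | 0.0050 M | 0.0050 M |
| reagent | 1.20 equiv | 1.20 equiv | 1.20 equiv | 1.20 equiv |
| precatalyst | 1 mol% | 2 mol% | 4 mol% | 8 mol% |
| right-handed substrate | 0.0050 M | 0.0050 M | 0.0050 M | 0.0050 M |
| time | 25 s | 25 s | 25 s | 25 s |

1. [left-handed product] at the end for zeta, eta, epsilon, beta, in this order
2. how the row runs (rises all the way / hardly changes / falls all the way / falls, then rises / rises, then falls)

- free catalyst is single-handed; left-handed substrate and right-handed substrate are mirror images of each other, charged as a racemate, each of them at the stated concentration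
- "hardly changes" means that all values lie within two and a half points (for a concentration: within two and a half percent of the largest)
- run time (zeta): 25 s

1. Balance. The reagent, 0.00600 M, is charged in a smaller amount than the two substrates together, 0.0100 M, so it is the limiting reagent. Each reagent lost becomes one product, left-handed or right-handed.

2. Catalyst. By 25 s the precatalyst has released 17.3% of itself. Integrated over the run, this equals the whole catalyst charge working for 2.23 s.

3. Sharing. Released catalyst divides among its forms as in equilibrium, because unbinding is faster than the reagent steps: 1790 s⁻¹ against 5.24 s⁻¹ for intermediate A, and 22.5 s⁻¹ against 1.01 s⁻¹ for intermediate B. With substrates held at their charge, the weights are 1 for free catalyst, 0.700 for intermediate A and 2.60 for intermediate B. Active catalyst therefore consumes reagent with a mean constant of 244 M⁻¹ s⁻¹.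

4. Reagent balance. c(reagent) falls as exp(−D) of its charge, where D is the reagent demand, the mean constant times the catalyst charged times that working time. D is 0.0272 in zeta, and it grows with loading to 0.0544 in eta, 0.109 in epsilon and 0.218 in beta.

5. The question turned round. For a row that hardly changes, with the share of step 6 held, the reckoned reagent left in zeta has to lie inside the margin. D of 4 there leaves 1.83%, inside the margin, but zeta stands 147 times below that.

6. The row. The left-handed step takes 58.3% of the reagent flow, so c(left-handed product) = that share × charge × (1 − exp(−D)). This gives 9.40 × 10⁻⁵ M, 1.85 × 10⁻⁴ M, 3.61 × 10⁻⁴ M and 6.85 × 10⁻⁴ M, rising throughout.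

The forecast gives 9.400 × 10⁻⁵ M, 1.840 × 10⁻⁴ M, 3.550 × 10⁻⁴ M and 6.660 × 10⁻⁴ M, rises all the way, reasoning that the left-handed channel “gives product almost in proportion to catalyst loading”; its last value lies below this reckoning.

The simulation gives 9.60 × 10⁻⁵ M, 1.89 × 10⁻⁴ M, 3.64 × 10⁻⁴ M and 6.81 × 10⁻⁴ M, rises all the way.

In beta the demand of 0.218 is smaller than the 4 that a row which hardly changes asks of zeta, and exp(−D) gives 80.4% of the reagent left, against 81% found unbound at 25.0 s. In epsilon the demand of 0.109 gives 89.7%, against 90% found at 25.0 s.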